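**Plan**

1. Retrosynthesis: the two silyl ethers of ring B are removed last. Ring A is then cut at C8–C8a, C7–C8, C5–C6 and C4a–C5 into a 6-(2-diazopropanoyl)-4-pyranone and methoxyacetylene.
2. The pyranone is cut at its C2–aryl bond (Suzuki coupling) into brominated, O-methylated kojic acid and an arylboronate from 2-methoxyresorcinol. The diazo ketone side chain comes from the kojic hydroxymethyl group by oxidation and acylation of diazoethane.
3. Forward: ring C is present from the start as kojic acid, ring B is attached by cross-coupling, and ring A is built last in one operation (Wolff rearrangement, ketene–alkyne (2+2) addition, 4π opening, 6π closure).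
4. Enabling feature: ring A carries OH at C5, H at C6, OMe at C7 and Me at C8, which is the sequence C(OH)–CH–C(OMe)–C(Me) that a methyl(vinyl)ketene and HC≡COMe deliver. The fusion atoms C4a and C8a are the CH carbon and the O-bearing carbon of a pyranone C=C bond, which serves as the vinyl unit.
5. Stereochemistry: the target has no stereocentre. The only selectivity is regiochemical and is fixed by the polarity of the ynol ether and the connectivity of the two partners.

Key step: step 11

Remark: the ring B phenols are carried as triisopropylsilyl ethers, not benzyl ethers, because the iridium-catalysed C–H borylation used to make the boronate would also attack benzyl rings. Below, Ar means 4-methoxy-3,5-bis(triisopropylsilyloxy)phenyl.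

**Route**

Step 1
Reactants: 1 kojic acid (5-hydroxy-2-(hydroxymethyl)-4H-pyran-4-one)
Product: 2 2-bromo-3-hydroxy-6-(hydroxymethyl)-4H-pyran-4-one (6-bromokojic acid)
Conditions: NBS (1.05 equiv), DMF, 0 °C to rt
Reagents that add atoms: N-bromosuccinimide, O=C1CCC(=O)N1Br
Why: Electrophilic bromination of an enol: the C5 hydroxyl of kojic acid activates only the adjacent ring CH (C6), the site at which kojic acid is known to take up electrophiles.

Step 2
Reactants: 2 2-bromo-3-hydroxy-6-(hydroxymethyl)-4H-pyran-4-one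
Product: 3 2-bromo-6-(hydroxymethyl)-3-methoxy-4H-pyran-4-one
Conditions: MeI (1.2 equiv), K2CO3 (1.1 equiv), DMF, rt
Reagents that add atoms: iodomethane, CI
Why: Williamson etherification: K2CO3 deprotonates only the acidic enolic hydroxyl (not the primary alcohol), and the enolate oxygen is methylated by MeI in an SN2 reaction.

Step 3
Reactants: 4 2-methoxyresorcinol (2-methoxybenzene-1,3-diol)
Product: 5 2-methoxy-1,3-bis(triisopropylsilyloxy)benzene
Conditions: iPr3SiCl (2.4 equiv), imidazole (5 equiv), DMAP (cat.), DMF, rt to 40 °C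
Reagents that add atoms: chlorotriisopropylsilane, CC(C)[Si](Cl)(C(C)C)C(C)C
Why: Imidazole-promoted silylation of phenols; the bulky silyl groups should withstand base, oxidants, acid chlorides, light and heat later on and are removed by fluoride.

Step 4
Reactants: 5 2-methoxy-1,3-bis(triisopropylsilyloxy)benzene
Product: 6 2-Ar-4,4,5,5-tetramethyl-1,3,2-dioxaborolane (Ar–Bpin)
Conditions: [Ir(OMe)(cod)]2 (1.5 mol%), 4,4'-di-tert-butyl-2,2'-bipyridine (3 mol%), B2pin2 (1.0 equiv), THF, 80 °C
Reagents that add atoms: bis(pinacolato)diboron, CC1(C)OB(OC1(C)C)B1OC(C)(C)C(C)(C)O1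
Why: Iridium-catalysed C–H borylation (Ishiyama–Miyaura–Hartwig) is governed by sterics and should borylate the only C–H bond with no ortho substituent, C5 of the arene, while the silyl groups offer no competing aromatic C–H bonds.

Step 5
Reactants: 3 2-bromo-6-(hydroxymethyl)-3-methoxy-4H-pyran-4-one; 6 Ar–Bpin
Product: 7 2-Ar-6-(hydroxymethyl)-3-methoxy-4H-pyran-4-one
Conditions: Pd(dppf)Cl2 (5 mol%), K3PO4 (3 equiv), 1,4-dioxane–H2O (5:1), 70 °C
Reagents that add atoms: none
Why: Suzuki–Miyaura coupling: the C2–Br bond of the 4-pyranone is a vinylogous acyl bromide that adds readily to zerovalent palladium, and the free primary alcohol and the silyl ethers tolerate the mild phosphate base.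

Step 6
Reactants: 7 2-Ar-6-(hydroxymethyl)-3-methoxy-4H-pyran-4-one
Product: 8 6-Ar-5-methoxy-4-oxo-4H-pyran-2-carboxylic acid
Conditions: TEMPO (0.2 equiv), PhI(OAc)2 (2.2 equiv), MeCN–H2O (1:1), rt
Reagents that add atoms: water, O
Why: Oxoammonium (TEMPO) catalysis with PhI(OAc)2 as terminal oxidant takes the activated primary alcohol to the aldehyde and, through its hydrate in aqueous acetonitrile, on to the acid, without touching silyl ethers, methyl ethers or the pyranone.

Step 7
Reactants: 8 6-Ar-5-methoxy-4-oxo-4H-pyran-2-carboxylic acid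
Product: 9 6-Ar-5-methoxy-4-oxo-4H-pyran-2-carbonyl chloride (used crude after evaporation)
Conditions: (COCl)2 (1.3 equiv), DMF (cat.), CH2Cl2, 0 °C to rt
Reagents that add atoms: oxalyl chloride, O=C(Cl)C(=O)Cl
Why: Acid chloride formation through the Vilsmeier-type chloroiminium from oxalyl chloride and DMF, routine for 4-oxo-4H-pyran-2-carboxylic acids; the cold, anhydrous conditions should leave the aryl silyl ethers and the pyranone carbonyl untouched.

Step 8
Reactants: 10 N-ethyl-N-nitrosourea
Product: 11 diazoethane (ethereal solution, dried over KOH pellets, used at once)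
Conditions: 40% aq. KOH, Et2O, 0 °C
Reagents that add atoms: none
Why: Alkaline cleavage of an N-alkyl-N-nitrosourea is the standard preparation of diazoalkanes: hydroxide attacks the urea carbonyl and the resulting diazotate loses water to give diazoethane, which is kept cold in ether.

Step 9
Reactants: 9 6-Ar-5-methoxy-4-oxo-4H-pyran-2-carbonyl chloride; 11 diazoethane (about 3 equiv)
Product: 12 2-Ar-6-(2-diazopropanoyl)-3-methoxy-4H-pyran-4-one
Conditions: Et2O–THF, −20 to 0 °C; excess diazoethane quenched with AcOH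
Reagents that add atoms: none
Why: Acylation of a diazoalkane by an acid chloride (first stage of the Arndt–Eistert sequence): the diazo carbon attacks the acyl chloride and a second equivalent of diazoethane removes the HCl as chloroethane, while the absence of α-hydrogens in 9 excludes ketene formation.

Step 10
Reactants: 13 chloroacetaldehyde dimethyl acetal (2-chloro-1,1-dimethoxyethane)
Product: 15 methoxyacetylene, via sodium methoxyacetylide 14 (not isolated)
Conditions: NaNH2 (3 equiv, from Na, cat. Fe(NO3)3), liquid NH3, −35 °C; NH3 evaporated; saturated aq. NaCl, −20 °C; distilled into a cold trap and stored cold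
Reagents that add atoms: none
Why: Twofold elimination with NaNH2 in liquid ammonia (loss of HCl and of methanol) followed by deprotonation gives the acetylide, which cold brine protonates; this is the established preparation of 1-alkoxyalkynes from chloroacetals.

Step 11
Reactants: 12 2-Ar-6-(2-diazopropanoyl)-3-methoxy-4H-pyran-4-one; 15 methoxyacetylene (4 equiv)
Product: 20 2-Ar-5-hydroxy-3,7-dimethoxy-8-methyl-4H-chromen-4-one, via methyl(pyranonyl)ketene 16 (not isolated), via 4-pyranonylcyclobutenone 17 (not isolated), via dienylketene 18 (not isolated), via 4aH-chromene-4,5-dione 19 (not isolated)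
Conditions: hν (Pyrex-filtered medium-pressure Hg lamp or 365 nm LEDs), ClCH2CH2Cl, 5 °C; then sealed tube, 80 °C
Reagents that add atoms: none
Why: Irradiation expels N2 from 12 and the pyranone carbon migrates to the carbene carbon (photochemical Wolff rearrangement), giving ketene 16, whose C=C bond adds the ynol ether 15 in a (2+2) cycloaddition to close the four-membered ring of cyclobutenone 17. A 4π electrocyclic opening of 17 gives dienylketene 18 (the unproductive geometric isomer can return through reclosure), and the isomer with the ketene cis to the pyranone closes onto the pyranone CH carbon to give dienone 19, which tautomerises to phenol 20 with its OH hydrogen-bonded to the C4 carbonyl. The closest known reaction type is the Danheiser benzannulation of unsaturated α-diazo ketones with alkoxy- and siloxyalkynes. Ring A, the only ring that remains, is closed by a thermal disrotatory 6π electrocyclisation in which the electrophilic ketene carbon bonds to C5 of the pyranone, the nucleophilic β-carbon of its enol ether, so the closure is polarity-matched. No stereocentre is formed in 20: the quaternary carbon of 17 and C4a of 19 are transient, racemic and erased by ring opening and aromatisation. The selectivity needed is regiochemical, and the polarisation of the ynol ether secures it: its unsubstituted carbon bonds to the ketene carbonyl carbon, so OMe ends at C7 beside the C8 methyl and the CH ends at C6.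

Step 12
Reactants: 20 2-Ar-5-hydroxy-3,7-dimethoxy-8-methyl-4H-chromen-4-one
Product: 21 2-(3,5-dihydroxy-4-methoxyphenyl)-5-hydroxy-3,7-dimethoxy-8-methyl-4H-chromen-4-one (target)
Conditions: Bu4NF (2.5 equiv), AcOH (2.5 equiv), THF, 0 °C to rt
Reagents that add atoms: none
Why: Fluoride-induced cleavage of aryl silyl ethers, driven by the Si–F bond; the buffered conditions should leave the three methyl ethers, the chromone and the chelated C5 phenol unchanged.

**Compound list**

1 | kojic acid, 5-hydroxy-2-(hydroxymethyl)-4H-pyran-4-one | OCc1cc(=O)c(O)co1 | starting material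
2 | 2-bromo-3-hydroxy-6-(hydroxymethyl)-4H-pyran-4-one | OCc1cc(=O)c(O)c(Br)o1 | intermediate
3 | 2-bromo-6-(hydroxymethyl)-3-methoxy-4H-pyran-4-one | OCc1cc(=O)c(OC)c(Br)o1 | intermediate
4 | 2-methoxyresorcinol, 2-methoxybenzene-1,3-diol | COc1c(O)cccc1O | starting material
5 | 2-methoxy-1,3-bis(triisopropylsilyloxy)benzene | COc1c(O[Si](C(C)C)(C(C)C)C(C)C)cccc1O[Si](C(C)C)(C(C)C)C(C)C | intermediate
6 | 2-[4-methoxy-3,5-bis(triisopropylsilyloxy)phenyl]-4,4,5,5-tetramethyl-1,3,2-dioxaborolane | COc1c(O[Si](C(C)C)(C(C)C)C(C)C)cc(B2OC(C)(C)C(C)(C)O2)cc1O[Si](C(C)C)(C(C)C)C(C)C | intermediate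
7 | 6-(hydroxymethyl)-3-methoxy-2-[4-methoxy-3,5-bis(triisopropylsilyloxy)phenyl]-4H-pyran-4-one | OCc1cc(=O)c(OC)c(-c2cc(O[Si](C(C)C)(C(C)C)C(C)C)c(OC)c(O[Si](C(C)C)(C(C)C)C(C)C)c2)o1 | intermediate
8 | 5-methoxy-6-[4-methoxy-3,5-bis(triisopropylsilyloxy)phenyl]-4-oxo-4H-pyran-2-carboxylic acid | OC(=O)c1cc(=O)c(OC)c(-c2cc(O[Si](C(C)C)(C(C)C)C(C)C)c(OC)c(O[Si](C(C)C)(C(C)C)C(C)C)c2)o1 | intermediate
9 | 5-methoxy-6-[4-methoxy-3,5-bis(triisopropylsilyloxy)phenyl]-4-oxo-4H-pyran-2-carbonyl chloride | ClC(=O)c1cc(=O)c(OC)c(-c2cc(O[Si](C(C)C)(C(C)C)C(C)C)c(OC)c(O[Si](C(C)C)(C(C)C)C(C)C)c2)o1 | intermediate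
10 | N-ethyl-N-nitrosourea | CCN(N=O)C(N)=O | starting material
11 | diazoethane | CC=[N+]=[N-] | intermediate
12 | 6-(2-diazopropanoyl)-3-methoxy-2-[4-methoxy-3,5-bis(triisopropylsilyloxy)phenyl]-4H-pyran-4-one | CC(=[N+]=[N-])C(=O)c1cc(=O)c(OC)c(-c2cc(O[Si](C(C)C)(C(C)C)C(C)C)c(OC)c(O[Si](C(C)C)(C(C)C)C(C)C)c2)o1 | intermediate
13 | chloroacetaldehyde dimethyl acetal, 2-chloro-1,1-dimethoxyethane | COC(CCl)OC | starting material
14 | sodium methoxyacetylide | [Na+].[C-]#COC | intermediate
15 | methoxyacetylene | COC#C | intermediate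
16 | 2-{5-methoxy-6-[4-methoxy-3,5-bis(triisopropylsilyloxy)phenyl]-4-oxo-4H-pyran-2-yl}prop-1-en-1-one (ketene) | CC(=C=O)c1cc(=O)c(OC)c(-c2cc(O[Si](C(C)C)(C(C)C)C(C)C)c(OC)c(O[Si](C(C)C)(C(C)C)C(C)C)c2)o1 | intermediate
17 | 3-methoxy-4-methyl-4-{5-methoxy-6-[4-methoxy-3,5-bis(triisopropylsilyloxy)phenyl]-4-oxo-4H-pyran-2-yl}cyclobut-2-en-1-one (racemic) | COC1=CC(=O)C1(C)c3cc(=O)c(OC)c(-c2cc(O[Si](C(C)C)(C(C)C)C(C)C)c(OC)c(O[Si](C(C)C)(C(C)C)C(C)C)c2)o3 | intermediate
18 | (3E)-3-methoxy-4-{5-methoxy-6-[4-methoxy-3,5-bis(triisopropylsilyloxy)phenyl]-4-oxo-4H-pyran-2-yl}penta-1,3-dien-1-one (ketenyl CH cis to the pyranone) | O=C=C/C(OC)=C(C)\c1cc(=O)c(OC)c(-c2cc(O[Si](C(C)C)(C(C)C)C(C)C)c(OC)c(O[Si](C(C)C)(C(C)C)C(C)C)c2)o1 | intermediate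
19 | 3,7-dimethoxy-2-[4-methoxy-3,5-bis(triisopropylsilyloxy)phenyl]-8-methyl-4aH-chromene-4,5-dione (racemic) | COC1=CC(=O)C2C(=O)C(OC)=C(c3cc(O[Si](C(C)C)(C(C)C)C(C)C)c(OC)c(O[Si](C(C)C)(C(C)C)C(C)C)c3)OC2=C1C | intermediate
20 | 5-hydroxy-3,7-dimethoxy-2-[4-methoxy-3,5-bis(triisopropylsilyloxy)phenyl]-8-methyl-4H-chromen-4-one | COc1cc(O)c2c(=O)c(OC)c(-c3cc(O[Si](C(C)C)(C(C)C)C(C)C)c(OC)c(O[Si](C(C)C)(C(C)C)C(C)C)c3)oc2c1C | intermediate
21 | 2-(3,5-dihydroxy-4-methoxyphenyl)-5-hydroxy-3,7-dimethoxy-8-methyl-4H-chromen-4-one | COc1cc(O)c2c(=O)c(OC)c(-c3cc(O)c(OC)c(O)c3)oc2c1C | target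

**Step count**

Total: 12 steps. Longest linear sequence: 8 steps (steps 1, 2, 5, 6, 7, 9, 11, 12 from kojic acid).

**Steps most likely to fail**

Step 11 is the riskiest. Light absorbed by the 2-aryl-4-pyranone chromophore may drive pyranone photoisomerisation or hydrogen abstraction from the 3-methoxy group instead of nitrogen loss. The carbene may also undergo a 1,2-hydrogen shift to an enone, and the ketene may be lost to dimerisation before it meets the volatile alkyne. The fallback generates the same ketene in the dark. It sets out from 12, which is heated in benzyl alcohol and 2,4,6-collidine at about 170 °C (thermal Wolff rearrangement with trapping by the alcohol) to give benzyl 2-{5-methoxy-6-Ar-4-oxo-4H-pyran-2-yl}propanoate F1. Hydrogenolysis (H2, Pd/C, EtOAc) gives 2-{5-methoxy-6-Ar-4-oxo-4H-pyran-2-yl}propanoic acid F2, and (COCl)2 with catalytic DMF gives 2-{5-methoxy-6-Ar-4-oxo-4H-pyran-2-yl}propanoyl chloride F3. Dehydrochlorination of F3 with Et3N in toluene in the presence of excess 15, at 0 °C and then 80 °C, forms ketene 16, which should run through 17, 18 and 19 as before. The fallback comes back to the route at 20.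

Step 9 is second. Diazoethane may add as a 1,3-dipole across the C=C bond of the pyranone that is activated by both the ring carbonyl and the acyl group, giving pyrazolines in competition with C-acylation. The fallback avoids diazoethane. It sets out from 9, which undergoes Negishi acylation (Et2Zn, Pd(PPh3)4 cat., THF, 0 °C to rt) to give the ethyl ketone 2-Ar-3-methoxy-6-propanoyl-4H-pyran-4-one F4. Enolisation with LiN(SiMe3)2 and trifluoroacetylation with CF3CO2CH2CF3 (THF, −78 °C) gives 4,4,4-trifluoro-1-{5-methoxy-6-Ar-4-oxo-4H-pyran-2-yl}-2-methylbutane-1,3-dione F5, used crude. Detrifluoroacetylative diazo transfer (MsN3, Et3N, H2O, MeCN, rt) then comes back to the route at 12.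

Step 5 is third. Addition–elimination displacement of the C2 bromide by hydroxide, or by the primary alkoxide of a second molecule, and protodeboronation of the electron-rich boronate may outrun transmetalation. The fallback changes the order of oxidation and coupling. It sets out from 3, which is oxidised (CrO3, H2SO4, acetone, 0 °C) to 6-bromo-5-methoxy-4-oxo-4H-pyran-2-carboxylic acid F6. Its potassium carboxylate carries no alkoxide and repels hydroxide; it is coupled with 6 (Pd(dppf)Cl2, K3PO4, 1,4-dioxane–H2O, 70 °C). This comes back to the route at 8 and bypasses 7 and step 6.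

**Further compounds**

F1 | step 11 | benzyl 2-{5-methoxy-6-[4-methoxy-3,5-bis(triisopropylsilyloxy)phenyl]-4-oxo-4H-pyran-2-yl}propanoate (racemic) | CC(C(=O)OCc3ccccc3)c1cc(=O)c(OC)c(-c2cc(O[Si](C(C)C)(C(C)C)C(C)C)c(OC)c(O[Si](C(C)C)(C(C)C)C(C)C)c2)o1
F2 | step 11 | 2-{5-methoxy-6-[4-methoxy-3,5-bis(triisopropylsilyloxy)phenyl]-4-oxo-4H-pyran-2-yl}propanoic acid (racemic) | CC(C(O)=O)c1cc(=O)c(OC)c(-c2cc(O[Si](C(C)C)(C(C)C)C(C)C)c(OC)c(O[Si](C(C)C)(C(C)C)C(C)C)c2)o1
F3 | step 11 | 2-{5-methoxy-6-[4-methoxy-3,5-bis(triisopropylsilyloxy)phenyl]-4-oxo-4H-pyran-2-yl}propanoyl chloride (racemic) | CC(C(Cl)=O)c1cc(=O)c(OC)c(-c2cc(O[Si](C(C)C)(C(C)C)C(C)C)c(OC)c(O[Si](C(C)C)(C(C)C)C(C)C)c2)o1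
F4 | step 9 | 3-methoxy-2-[4-methoxy-3,5-bis(triisopropylsilyloxy)phenyl]-6-propanoyl-4H-pyran-4-one | CCC(=O)c1cc(=O)c(OC)c(-c2cc(O[Si](C(C)C)(C(C)C)C(C)C)c(OC)c(O[Si](C(C)C)(C(C)C)C(C)C)c2)o1
F5 | step 9 | 4,4,4-trifluoro-1-{5-methoxy-6-[4-methoxy-3,5-bis(triisopropylsilyloxy)phenyl]-4-oxo-4H-pyran-2-yl}-2-methylbutane-1,3-dione (racemic) | CC(C(=O)C(F)(F)F)C(=O)c1cc(=O)c(OC)c(-c2cc(O[Si](C(C)C)(C(C)C)C(C)C)c(OC)c(O[Si](C(C)C)(C(C)C)C(C)C)c2)o1
F6 | step 5 | 6-bromo-5-methoxy-4-oxo-4H-pyran-2-carboxylic acid | OC(=O)c1cc(=O)c(OC)c(Br)o1
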